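The target is cut at C1–C8a of the dihydronaphthalene ring. C1 is a lone methine lodged between C2, the α-carbon of the aroyl ketone, and arene carbon C8a, which lies para to the C6 methoxy group; both neighbours are latent nucleophiles. The key step therefore stitches one formyl-level carbon between them in a single operation: aminomethylenation of an acyclic γ-hydroxy ketone at C2, then acid-triggered Friedel–Crafts closure at C8a, during which the C3 hydroxymethyl oxygen holds C1 in a temporary dihydrofuran that reopens as the carbocycle forms. The precursor already carries the C3 stereocentre, set by one organocatalytic α-alkylation.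

Key step: step 3

Remark on numbering: C1–C8a are the locants of the 3,4-dihydronaphthalene ring of the target (C1 vinylic CH, C2 aroyl-bearing carbon, C3 stereocentre, C4 CH2, C6 OMe, C7 OH).

Assumption: compounds 1, 2 and 4 are taken as catalogue compounds; the sense of induction in step 2 follows the accepted enamine shielding model, and the (2S,5R) catalyst would be used if the opposite sense were found.

Step 1
Reactants: 1 1-(benzyloxy)-4-bromo-2-methoxybenzene; 2 prop-2-en-1-ol
Product: 3 3-[4-(benzyloxy)-3-methoxyphenyl]propanal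
Conditions: Pd(OAc)2 (cat.), Bu4NBr, NaHCO3, DMF, 100 °C
Reagents that add atoms: none
Why: Heck reaction of an aryl bromide with allyl alcohol under phosphine-free, ammonium-salt-promoted conditions: aryl-palladium adds to the terminal alkene carbon and β-hydride elimination toward the carbinol carbon gives an enol that tautomerises to the 3-arylpropanal; no stereocentre is formed.

Step 2
Reactants: 3 3-[4-(benzyloxy)-3-methoxyphenyl]propanal (2 equiv); 4 2-bromo-1-[4-(benzyloxy)-3-methoxyphenyl]ethan-1-one
Product: 6 (3R)-1,4-bis[4-(benzyloxy)-3-methoxyphenyl]-3-(hydroxymethyl)butan-1-one, via keto-aldehyde 5 (not isolated)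
Conditions: (2R,5S)-2-tert-butyl-3,5-dimethylimidazolidin-4-one·TfOH (20 mol %), Ru(bpy)3Cl2 (0.5 mol %), 2,6-lutidine, DMF, visible light, 23 °C; then dilute with CH2Cl2–MeOH, NaBH4, −50 °C
Reagents that add atoms: none
Why: Photoredox-organocatalytic enamine α-alkylation of an aldehyde: Ru(I) reduces 4 to the electrophilic phenacyl radical, which adds to the E-enamine of 3 on the Si face left open by the C5 methyl group of the (2R,5S) catalyst and so sets C3 as R, and NaBH4 at low temperature then reduces the epimerisable aldehyde of 5 in the same flask while the electron-rich aryl ketone is spared.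

Step 3
Reactants: 6 (3R)-1,4-bis[4-(benzyloxy)-3-methoxyphenyl]-3-(hydroxymethyl)butan-1-one
Product: 9 [(3R)-7-(benzyloxy)-3-(hydroxymethyl)-6-methoxy-3,4-dihydronaphthalen-2-yl][4-(benzyloxy)-3-methoxyphenyl]methanone, via enaminone 7 (not isolated), via dihydrofuranyl ketone 8 (not isolated)
Conditions: t-BuOCH(NMe2)2 (3 equiv), PhMe, 90 °C; evaporate; then TFA, CH2Cl2, 0 °C to rt
Reagents that add atoms: tert-butoxybis(dimethylamino)methane, CC(C)(C)OC(N(C)C)N(C)C
Why: The aminal ester condenses at the only enolisable position, C2, to give enaminone 7, and acid then exchanges the amine for the C3 hydroxymethyl oxygen to give the cyclic vinylogous ester 8, whose O-protonated form is an oxocarbenium ion at C1. Arene carbon C8a, para to the C6 methoxy group, attacks C1 (6-exo-trig Friedel–Crafts closure of the carbocycle), and acid-catalysed β-elimination of the bridging ether oxygen then opens the furan ring, releasing the CH2OH group and the C1=C2 enone. The closest known reaction type is the acid-mediated cyclodehydration of α-formyl (hydroxymethylene) γ-aryl ketones and esters to 3,4-dihydronaphthalenes (Bradsher-type cyclodehydration, an intramolecular Friedel–Crafts hydroxyalkylation–elimination). The dihydrofuran ring of 8 is closed by 5-exo-trig addition–elimination and is only temporary. No stereocentre is created; C3 is not enolisable and is carried through unchanged. The step needs attack at C1 and not at the ketone carbon, which the unhindered formyl-level C1 and the deactivation of the ketone carbon by its p-alkoxyaryl donor should secure, and it needs ring-B attack at C8a, which the para-directing C6 methoxy group and the hindered alternative ortho site should secure.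

Step 4
Reactants: 9 [(3R)-7-(benzyloxy)-3-(hydroxymethyl)-6-methoxy-3,4-dihydronaphthalen-2-yl][4-(benzyloxy)-3-methoxyphenyl]methanone
Product: 10 [(3R)-7-hydroxy-3-(hydroxymethyl)-6-methoxy-3,4-dihydronaphthalen-2-yl](4-hydroxy-3-methoxyphenyl)methanone
Conditions: BCl3 (1 M in CH2Cl2), pentamethylbenzene, CH2Cl2, −78 °C; MeOH quench
Reagents that add atoms: none
Why: Lewis-acid debenzylation with a non-Lewis-basic cation scavenger: BCl3 cleaves both aryl benzyl ethers at −78 °C and pentamethylbenzene traps the benzyl cations, so no reducing agent touches the C1=C2 enone and the methyl ethers and the C3 stereocentre are left alone.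

Compound list
1 | 1-(benzyloxy)-4-bromo-2-methoxybenzene | COc1cc(Br)ccc1OCc1ccccc1 | starting material
2 | prop-2-en-1-ol (allyl alcohol) | C=CCO | starting material
3 | 3-[4-(benzyloxy)-3-methoxyphenyl]propanal | COc1cc(CCC=O)ccc1OCc1ccccc1 | intermediate
4 | 2-bromo-1-[4-(benzyloxy)-3-methoxyphenyl]ethan-1-one | COc1cc(C(=O)CBr)ccc1OCc1ccccc1 | starting material
5 | (2R)-2-{[4-(benzyloxy)-3-methoxyphenyl]methyl}-4-[4-(benzyloxy)-3-methoxyphenyl]-4-oxobutanal | COc1cc(C[C@H](CC(=O)c2ccc(OCc3ccccc3)c(OC)c2)C=O)ccc1OCc1ccccc1 | intermediate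
6 | (3R)-1,4-bis[4-(benzyloxy)-3-methoxyphenyl]-3-(hydroxymethyl)butan-1-one | COc1cc(C[C@H](CC(=O)c2ccc(OCc3ccccc3)c(OC)c2)CO)ccc1OCc1ccccc1 | intermediate
7 | (3R)-1,4-bis[4-(benzyloxy)-3-methoxyphenyl]-2-[(dimethylamino)methylidene]-3-(hydroxymethyl)butan-1-one (C=C geometry of no consequence) | COc1cc(C[C@H](C(=CN(C)C)C(=O)c2ccc(OCc3ccccc3)c(OC)c2)CO)ccc1OCc1ccccc1 | intermediate
8 | [(3R)-3-{[4-(benzyloxy)-3-methoxyphenyl]methyl}-2,3-dihydrofuran-4-yl][4-(benzyloxy)-3-methoxyphenyl]methanone | COc1cc(C[C@H]2COC=C2C(=O)c2ccc(OCc3ccccc3)c(OC)c2)ccc1OCc1ccccc1 | intermediate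
9 | [(3R)-7-(benzyloxy)-3-(hydroxymethyl)-6-methoxy-3,4-dihydronaphthalen-2-yl][4-(benzyloxy)-3-methoxyphenyl]methanone | COc1cc(C(=O)C2=Cc3cc(OCc4ccccc4)c(OC)cc3C[C@H]2CO)ccc1OCc1ccccc1 | intermediate
10 | [(3R)-7-hydroxy-3-(hydroxymethyl)-6-methoxy-3,4-dihydronaphthalen-2-yl](4-hydroxy-3-methoxyphenyl)methanone (CNP0352298.1) | COc1cc(C(=O)C2=Cc3cc(O)c(OC)cc3C[C@H]2CO)ccc1O | target

Total step count: 4
Longest linear sequence: 4 steps (1 → 3 → 6 → 9 → 10)

Steps most likely to fail

1. Step 3 (key step). What may go wrong: slow aminomethylenation at the β-branched C2 of an electron-rich aryl ketone, or ring closure of ring B onto the ketone carbon in place of C1. Fallback (ring closure by Heck reaction in place of Friedel–Crafts chemistry), setting out from 6: NBS in MeCN at 0 °C should brominate ring B para to its methoxy group to give the ring-B bromide F1. α-Methylenation with paraformaldehyde and N-methylanilinium trifluoroacetate in refluxing THF should give the α-methylene ketone F2. Pd(OAc)2, P(o-tol)3, K2CO3 in DMF at 90 °C should then close the ring by 6-endo Heck arylation of the enone β-carbon, with β-hydride elimination toward the new benzylic carbon, and return to the route at 9.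

2. Step 2. What may go wrong: insufficient facial control in the radical addition, enolisation of the α-branched keto-aldehyde before it is reduced, or over-reduction of the aryl ketone. Fallback (auxiliary control in place of catalysis), setting out from 3: Pinnick oxidation should give the propanoic acid F3. Pivaloyl chloride/Et3N followed by lithiated (S)-4-benzyl-1,3-oxazolidin-2-one should give the N-acyl oxazolidinone F4. NaHMDS in THF at −78 °C and bromide 4 should alkylate the chelated Z-enolate on the face away from the auxiliary benzyl group to give the (2R)-keto imide F5. LiBH4 should remove the auxiliary and also reduce the ketone to give the diol F6. MnO2 in CH2Cl2 should reoxidise only the benzylic alcohol and return to the route at 6.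

3. Step 4. What may go wrong: Lewis-acid attack on the methyl ethers or on the electron-rich styrenyl enone during debenzylation. Fallback (benzyl groups removed before any alkene exists, fluoride-labile groups carried through the key step), setting out from 6: H2, Pd/C in EtOAc should give the free bis-phenol F7. TIPSCl and imidazole in DMF should give the tris-silyl ether F8. The conditions of step 3 should give the tris-silylated dihydronaphthalene F9. TBAF/AcOH in THF at 0 °C should then give the target 10.

Further compounds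
F1 | step 3 | (3R)-4-[4-(benzyloxy)-2-bromo-5-methoxyphenyl]-1-[4-(benzyloxy)-3-methoxyphenyl]-3-(hydroxymethyl)butan-1-one | COc1cc(C[C@H](CC(=O)c2ccc(OCc3ccccc3)c(OC)c2)CO)c(Br)cc1OCc1ccccc1
F2 | step 3 | (3R)-4-[4-(benzyloxy)-2-bromo-5-methoxyphenyl]-1-[4-(benzyloxy)-3-methoxyphenyl]-3-(hydroxymethyl)-2-methylidenebutan-1-one | COc1cc(C[C@H](C(=C)C(=O)c2ccc(OCc3ccccc3)c(OC)c2)CO)c(Br)cc1OCc1ccccc1
F3 | step 2 | 3-[4-(benzyloxy)-3-methoxyphenyl]propanoic acid | COc1cc(CCC(=O)O)ccc1OCc1ccccc1
F4 | step 2 | (4S)-4-benzyl-3-{3-[4-(benzyloxy)-3-methoxyphenyl]propanoyl}-1,3-oxazolidin-2-one | COc1cc(CCC(=O)N2C(=O)OC[C@@H]2Cc2ccccc2)ccc1OCc1ccccc1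
F5 | step 2 | (4S)-4-benzyl-3-[(2R)-2-{[4-(benzyloxy)-3-methoxyphenyl]methyl}-4-[4-(benzyloxy)-3-methoxyphenyl]-4-oxobutanoyl]-1,3-oxazolidin-2-one | COc1cc(C[C@H](CC(=O)c2ccc(OCc3ccccc3)c(OC)c2)C(=O)N2C(=O)OC[C@@H]2Cc2ccccc2)ccc1OCc1ccccc1
F6 | step 2 | (2R)-2-{[4-(benzyloxy)-3-methoxyphenyl]methyl}-4-[4-(benzyloxy)-3-methoxyphenyl]butane-1,4-diol (mixture of C4 epimers) | COc1cc(C[C@H](CC(O)c2ccc(OCc3ccccc3)c(OC)c2)CO)ccc1OCc1ccccc1
F7 | step 4 | (3R)-1,4-bis(4-hydroxy-3-methoxyphenyl)-3-(hydroxymethyl)butan-1-one | COc1cc(C[C@H](CC(=O)c2ccc(O)c(OC)c2)CO)ccc1O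
F8 | step 4 | (3R)-1,4-bis{3-methoxy-4-[(triisopropylsilyl)oxy]phenyl}-3-{[(triisopropylsilyl)oxy]methyl}butan-1-one | COc1cc(C[C@H](CC(=O)c2ccc(O[Si](C(C)C)(C(C)C)C(C)C)c(OC)c2)CO[Si](C(C)C)(C(C)C)C(C)C)ccc1O[Si](C(C)C)(C(C)C)C(C)C
F9 | step 4 | {(3R)-6-methoxy-7-[(triisopropylsilyl)oxy]-3-{[(triisopropylsilyl)oxy]methyl}-3,4-dihydronaphthalen-2-yl}{3-methoxy-4-[(triisopropylsilyl)oxy]phenyl}methanone | COc1cc(C(=O)C2=Cc3cc(O[Si](C(C)C)(C(C)C)C(C)C)c(OC)cc3C[C@H]2CO[Si](C(C)C)(C(C)C)C(C)C)ccc1O[Si](C(C)C)(C(C)C)C(C)C
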